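The five C–Br bonds of rings A and B are formed in one electrophilic bromination, before ring C is attached. Ring A is numbered a1 (C–OH) to a6 (C–O–ring B), ring B b1 (C–O–ring A) to b6 (C–O–ring C). The bromines at a3, a5, b3, b4 and b5 all lie ortho or para to an oxygen-bearing carbon (a6, b1, b6), and a3 and a5 are meta to a1; a free hydroxyl on b6 and a formyl group on a1 therefore steer all five. The precursor is the halogen-free diaryl ether 2-(2-hydroxyphenoxy)benzaldehyde; afterwards b6–O is arylated, formyl becomes hydroxyl, and nitro becomes iodine.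

Key step: step 2

Remark on the chemistry: ring C is delivered as the electrophile 4-bromo-1-fluoro-2-nitrobenzene, because the bridging oxygen already belongs to ring B and an aryl donor must not bring a second oxygen; the nitro group is the latent iodine. This compound and 3,5-dibromo-2-fluorobenzaldehyde (used only in a fallback) are taken to be catalogue compounds. No compound of the main route has a stereocentre.

Step 1
Reactants: 1 catechol (3 equiv); 2 2-fluorobenzaldehyde
Product: 3 2-(2-hydroxyphenoxy)benzaldehyde
Conditions: K2CO3, DMF, 100 °C, N2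
Reagents that add atoms: none
Why: Nucleophilic aromatic substitution (SNAr): the mono-phenoxide of catechol adds to the fluorine-bearing carbon, which the ortho formyl group activates, and fluoride leaves, while the excess of the symmetrical diol under N2 should suppress double arylation and air oxidation.

Step 2
Reactants: 3 2-(2-hydroxyphenoxy)benzaldehyde
Product: 4 3,5-dibromo-2-(3,4,5-tribromo-2-hydroxyphenoxy)benzaldehyde
Conditions: Br2 (5.1 equiv), NaOAc, AcOH, rt → 60 °C
Reagents that add atoms: bromine, BrBr
Why: Five successive electrophilic aromatic substitutions take place, each by attack of Br2 on the ring to give an arenium ion that loses a proton to acetate: the electron-rich ring B is expected to react first at b5 and b3 (ortho and para to the free hydroxyl on b6) and then at b4 (para to the bridging oxygen on b1), and ring A then reacts at a3 and a5 (para and ortho to the bridging oxygen on a6), the two positions that the meta-directing formyl group on a1 also favours. The closest known reaction type is the exhaustive bromination of phenols, 2-alkoxyphenols and 2-alkoxybenzaldehydes with Br2 in buffered acetic acid, which follows the same ortho/para rules. No ring is closed and no stereocentre is formed. The selectivity needed is to stop at five bromines and leave b2, a2 and a4 as C–H: a2 and a4 are meta to the ether oxygen and ortho or para to the formyl group, so they are not activated, while b2 is meta to the hydroxyl, wedged between the aryloxy group and the b3 bromine, and sits on a ring already deactivated by three bromines; the charge of Br2 is held near five equivalents. NaOAc captures the HBr formed so that the medium stays mild, and water-free acetic acid should spare the formyl group from oxidation.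

Step 3
Reactants: 4 3,5-dibromo-2-(3,4,5-tribromo-2-hydroxyphenoxy)benzaldehyde; 5 4-bromo-1-fluoro-2-nitrobenzene
Product: 6 3,5-dibromo-2-[3,4,5-tribromo-2-(4-bromo-2-nitrophenoxy)phenoxy]benzaldehyde
Conditions: Cs2CO3, DMF, 45 °C
Reagents that add atoms: none
Why: SNAr on an ortho-fluoronitroarene: the b6 phenoxide of 4 displaces fluoride from 5 through a nitro-stabilised Meisenheimer adduct at a temperature low enough that the much less activated ring A and all C–Br bonds should stay untouched.

Step 4
Reactants: 6 3,5-dibromo-2-[3,4,5-tribromo-2-(4-bromo-2-nitrophenoxy)phenoxy]benzaldehyde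
Product: 8 3,5-dibromo-2-[3,4,5-tribromo-2-(4-bromo-2-nitrophenoxy)phenoxy]phenol, via aryl formate 7 (not isolated)
Conditions: mCPBA, CH2Cl2, 0 °C → 40 °C; then MeOH, HCl (cat.), rt
Reagents that add atoms: 3-chloroperoxybenzoic acid (mCPBA), OOC(=O)c1cccc(Cl)c1
Why: Dakin-type Baeyer–Villiger oxidation: the peracid adds to the formyl group and ring A migrates from carbon to oxygen in the Criegee adduct, assisted by the ortho aryloxy donor, to give formate 7, which acid-catalysed methanolysis cleaves to the phenol without exposing the nitro-activated diaryl ether to alkoxide.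

Step 5
Reactants: 8 3,5-dibromo-2-[3,4,5-tribromo-2-(4-bromo-2-nitrophenoxy)phenoxy]phenol
Product: 9 2-[2-(2-amino-4-bromophenoxy)-3,4,5-tribromophenoxy]-3,5-dibromophenol
Conditions: Fe powder, AcOH, EtOH, 70 °C
Reagents that add atoms: none
Why: Béchamp reduction: electron transfer from iron in acetic acid reduces the nitro group to the amine, and aryl bromides, diaryl ethers and the phenol are known to survive these conditions.

Step 6
Reactants: 9 2-[2-(2-amino-4-bromophenoxy)-3,4,5-tribromophenoxy]-3,5-dibromophenol
Product: 11 bromoiesol B, 3,5-dibromo-2-[3,4,5-tribromo-2-(4-bromo-2-iodophenoxy)phenoxy]phenol, via arenediazonium tosylate 10 (not isolated)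
Conditions: NaNO2 (1.05 equiv), p-TsOH·H2O, MeCN/H2O, 0–5 °C; then KI, 0 °C → rt
Reagents that add atoms: potassium iodide, [K+].[I-]; sodium nitrite, [Na+].[O-]N=O (its nitrogen remains only in intermediate 10)
Why: Diazotisation and iodide displacement (Sandmeyer-type iodination, which needs no copper salt): the aniline gives diazonium salt 10, iodide reduces it to an aryl radical that is trapped as the C–I bond with loss of N2, and the acidic medium keeps the ring A phenol from azo coupling.

Compound list
1 | catechol (benzene-1,2-diol) | Oc1ccccc1O | starting material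
2 | 2-fluorobenzaldehyde | O=Cc1ccccc1F | starting material
3 | 2-(2-hydroxyphenoxy)benzaldehyde | O=Cc1ccccc1Oc1ccccc1O | intermediate
4 | 3,5-dibromo-2-(3,4,5-tribromo-2-hydroxyphenoxy)benzaldehyde | O=Cc1cc(Br)cc(Br)c1Oc1cc(Br)c(Br)c(Br)c1O | intermediate
5 | 4-bromo-1-fluoro-2-nitrobenzene | [O-][N+](=O)c1cc(Br)ccc1F | starting material
6 | 3,5-dibromo-2-[3,4,5-tribromo-2-(4-bromo-2-nitrophenoxy)phenoxy]benzaldehyde | O=Cc1cc(Br)cc(Br)c1Oc1cc(Br)c(Br)c(Br)c1Oc1ccc(Br)cc1[N+](=O)[O-] | intermediate
7 | 3,5-dibromo-2-[3,4,5-tribromo-2-(4-bromo-2-nitrophenoxy)phenoxy]phenyl formate | O=COc1cc(Br)cc(Br)c1Oc1cc(Br)c(Br)c(Br)c1Oc1ccc(Br)cc1[N+](=O)[O-] | intermediate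
8 | 3,5-dibromo-2-[3,4,5-tribromo-2-(4-bromo-2-nitrophenoxy)phenoxy]phenol | Oc1cc(Br)cc(Br)c1Oc1cc(Br)c(Br)c(Br)c1Oc1ccc(Br)cc1[N+](=O)[O-] | intermediate
9 | 2-[2-(2-amino-4-bromophenoxy)-3,4,5-tribromophenoxy]-3,5-dibromophenol | Oc1cc(Br)cc(Br)c1Oc1cc(Br)c(Br)c(Br)c1Oc1ccc(Br)cc1N | intermediate
10 | 5-bromo-2-[2,3,4-tribromo-6-(2,4-dibromo-6-hydroxyphenoxy)phenoxy]benzenediazonium 4-methylbenzenesulfonate | Oc1cc(Br)cc(Br)c1Oc1cc(Br)c(Br)c(Br)c1Oc1ccc(Br)cc1[N+]#N.Cc1ccc(cc1)S(=O)(=O)[O-] | intermediate
11 | bromoiesol B, 3,5-dibromo-2-[3,4,5-tribromo-2-(4-bromo-2-iodophenoxy)phenoxy]phenol | Oc1cc(Br)cc(Br)c1Oc1cc(Br)c(Br)c(Br)c1Oc1ccc(Br)cc1I | target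

Total step count: 6
Longest linear sequence: 6 steps (from 1 and 2 to 11)

Steps most likely to fail

Step 2 (key step). Three processes could spoil it: a sixth substitution at b2 may set in before the last bromine enters the formyl-deactivated ring A at a5; ring A may stop at the monobromide; or ipso attack at a1 may expel the formyl group. Any of these would give mixtures of bromination levels that are hard to separate. The fallback brings the ring A bromines in ready-made. It sets out from catechol 1, which is arylated with 3,5-dibromo-2-fluorobenzaldehyde F1 (K2CO3, DMF, 80 °C, SNAr) to give 3,5-dibromo-2-(2-hydroxyphenoxy)benzaldehyde F2. Only the activated phenol ring of F2 then has to be brominated (Br2, 3.05 equiv, NaOAc, AcOH, rt), at b5, b3 and b4, and the route is rejoined at compound 4.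

Step 3. Under base, the b6 phenoxide may attack a6 of ring A, which the ortho formyl group activates, and ring A may wander from the b1 oxygen to the b6 oxygen through a spiro Meisenheimer adduct (Smiles rearrangement). This could outpace the arylation of a hindered, weakly nucleophilic phenoxide and would scramble which catechol oxygen carries which ring. The fallback removes the activation. It sets out from 4, whose formyl group is masked as the acetal 2,3,4-tribromo-6-[2,4-dibromo-6-(dimethoxymethyl)phenoxy]phenol F3 (HC(OMe)3, MeOH, p-TsOH cat., rt). F3 is arylated with 5 (Cs2CO3, DMF, 70 °C) to give 1,5-dibromo-3-(dimethoxymethyl)-2-[3,4,5-tribromo-2-(4-bromo-2-nitrophenoxy)phenoxy]benzene F4, and aqueous HCl in THF returns the aldehyde, rejoining the route at compound 6.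

Step 4. In the Criegee adduct, hydride migration may win over migration of the dibrominated, sterically twisted ring A, so that the peracid delivers the benzoic acid and not the formate. The fallback replaces the competing hydrogen by a methyl group, which migrates far less readily than any aryl group. It sets out from 6, which adds MeTi(OiPr)3 (THF, −20 °C, tolerant of the nitro group) to give racemic 1-{3,5-dibromo-2-[3,4,5-tribromo-2-(4-bromo-2-nitrophenoxy)phenoxy]phenyl}ethan-1-ol F5. Dess–Martin periodinane (CH2Cl2, rt) gives 1-{3,5-dibromo-2-[3,4,5-tribromo-2-(4-bromo-2-nitrophenoxy)phenoxy]phenyl}ethan-1-one F6. Baeyer–Villiger oxidation with CF3CO3H (from (CF3CO)2O and urea·H2O2, Na2HPO4, CH2Cl2) gives 3,5-dibromo-2-[3,4,5-tribromo-2-(4-bromo-2-nitrophenoxy)phenoxy]phenyl acetate F7, and HCl in MeOH cleaves the acetate, rejoining the route at compound 8.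

Further compounds
F1 | step 2 | 3,5-dibromo-2-fluorobenzaldehyde | O=Cc1cc(Br)cc(Br)c1F
F2 | step 2 | 3,5-dibromo-2-(2-hydroxyphenoxy)benzaldehyde | O=Cc1cc(Br)cc(Br)c1Oc1ccccc1O
F3 | step 3 | 2,3,4-tribromo-6-[2,4-dibromo-6-(dimethoxymethyl)phenoxy]phenol | COC(OC)c1cc(Br)cc(Br)c1Oc1cc(Br)c(Br)c(Br)c1O
F4 | step 3 | 1,5-dibromo-3-(dimethoxymethyl)-2-[3,4,5-tribromo-2-(4-bromo-2-nitrophenoxy)phenoxy]benzene | COC(OC)c1cc(Br)cc(Br)c1Oc1cc(Br)c(Br)c(Br)c1Oc1ccc(Br)cc1[N+](=O)[O-]
F5 | step 4 | racemic 1-{3,5-dibromo-2-[3,4,5-tribromo-2-(4-bromo-2-nitrophenoxy)phenoxy]phenyl}ethan-1-ol | CC(O)c1cc(Br)cc(Br)c1Oc1cc(Br)c(Br)c(Br)c1Oc1ccc(Br)cc1[N+](=O)[O-]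
F6 | step 4 | 1-{3,5-dibromo-2-[3,4,5-tribromo-2-(4-bromo-2-nitrophenoxy)phenoxy]phenyl}ethan-1-one | CC(=O)c1cc(Br)cc(Br)c1Oc1cc(Br)c(Br)c(Br)c1Oc1ccc(Br)cc1[N+](=O)[O-]
F7 | step 4 | 3,5-dibromo-2-[3,4,5-tribromo-2-(4-bromo-2-nitrophenoxy)phenoxy]phenyl acetate | CC(=O)Oc1cc(Br)cc(Br)c1Oc1cc(Br)c(Br)c(Br)c1Oc1ccc(Br)cc1[N+](=O)[O-]
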